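The feed is the easy rung: in birch and alder the starting material is in after 3.0 s, far sooner than the first clear target, read at 30.0 s in the midnight run.

| setting | midnight | birch | alder |
|---|---|---|---|
| starting material | 15 mM (fed, over 3.0 s) | 15 mM (fed, over 3.0 s) | 15 mM (fed, over 3.0 s) |
| catalyst | 5 mol% | 10 mol% | 10 mol% |
| temperature | −15 °C | −15 °C | 0 °C |
| remark | run made earlier; the fed solution adds 0.20 times the starting volume | the fed solution adds 0.20 times the starting volume | the fed solution adds 0.20 times the starting volume |
| time |  | 2.5 min | 2.5 min |

- midnight (time / s: target / %, isomer of the product / %): 10.0: 0, 0; 12.0: 1, 0; 20.0: 1, 0; 30.0: 9, 0; 50.0: 15, 5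

(scatter of a reading: 1.5 percentage points)

- amounts are per litre of the starting volume; all of the dose is in the solution fed
- steps thought possible: target <-> isomer of the product; starting material -> intermediate; catalyst + intermediate -> catalyst + target
- the earlier runs do not show what temperature does; that part of a forecast is a guess
- no earlier run changes the charge of catalyst; that part of a forecast is a guess

- the flask with the highest share of target in all that became target or isomer of the product ("all alike" if they lie within 1.5 percentage points) (birch / alder / all alike)
- share of target in all that became target or isomer of the product, birch
- share of target in all that became target or isomer of the product, alder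

The next rung is that lag, which I read as the intermediate building up. I carry it over to birch as a guess, although birch has twice the catalyst. Above it stands the ageing time τ, the lifetime of target against turning into isomer of the product: the area under the midnight target curve, divided by the isomer made. It rests on one reading.

τ = 58.0 s

With the isomer reading one scatter lower:

τ′ = 82.9 s

The top rung is the asked 2.5 min, longer than τ, while the lag is shorter. So I expect ageing to take a real part in birch, and I place birch near the crossing from kinetic to thermodynamic control. I let target arrive steadily from the lag L = 30.0 s to the reading time t and ignore the reverse step. With a = (t − L)/τ, the share of target is S = (1 − e^(−a))/a.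

Birch: a = 2.07, S = 42.2%

With τ′: a = 1.45, S = 52.8%

I give alder no number, since no earlier run shows temperature; I guess that it ages faster.

The forecast names birch, with 40% for birch and 29% for alder: “Alder is warmer, so it isomerises faster and should sit closer to equilibrium, giving a lower share.”

The flasks give 60.4% for birch and 37.2% for alder, so birch stands highest.

    target ⇌ isomer of the product (K = 1.70, k = 0.0410 s⁻¹, Ea = 67.0 kJ mol⁻¹, ΔH = −42.0 kJ mol⁻¹)
    starting material → intermediate (k = 0.0500 s⁻¹, Ea = 63.0 kJ mol⁻¹)
    catalyst + intermediate → catalyst + target (k = 100 M⁻¹ s⁻¹, Ea = 35.0 kJ mol⁻¹)
    (constants at 0 °C)

Birch stands above both my values of S, and the main reason for its share is the short time allowed: birch holds 60.4% at 2.5 min, and left ten times as long it holds 16.7%. On the neighbour, birch read at 1.50 min, the rule has a = 1.03 and gives S = 62.3%. With τ′ it gives 71.2%, and that flask holds 75.7%.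

The readings are calculated with made-up constants, and the scatter is random.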